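**Retrosynthetic overview**
Rings: A = resorcinol ring, B = catechol ring fused to the seven-membered ring, C = central monophenol ring, D = pendant catechol ring. All phenols travel as methyl ethers (14 <= 13).
Key disconnection: the bond between the bridge CH2 and ring A in the 9,10-dihydrophenanthrene (13 <= 11). Feature used: in 11 the exocyclic C5=CH2, the C4a–C4 bond of ring C and the C1'–C6' bond of ring A form a 2-vinylbiaryl hexatriene. Its ring A terminus C6' is meta to both oxygens, so polar closure is mismatched, yet it carries the very hydrogen that the C5 methine of the target needs.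
11 <= ketone 9 <= enone 8 (asymmetric hydrogenation sets the ring D methine) <= triflate 6 + boronic acid 7 (biaryl bond).
6 <= lactone 4/3 <= toluate 1 + benzophenone 2. Hidden symmetry: until the seven-membered ring closes, the future ring D methine carbon carries two identical veratryl groups, so the triarylalkene has no E/Z problem.
Order of ring formation: temporary lactone ring (opened again), seven-membered ring, biaryl bond, six-membered ring.

Key step: step 7

Assumption: one enantiomer of the phosphinooxazoline ligand is taken to deliver hydrogen to the face of 8 that gives (10S)-9; a calibration run settles the choice.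

Step 1
Reactants: 1 methyl 2-hydroxy-4-methoxy-6-methylbenzoate; 2 bis(3,4-dimethoxyphenyl)methanone
Product: 3 lactone phenol [3,3-bis(3,4-dimethoxyphenyl)-8-hydroxy-6-methoxy-3,4-dihydro-1H-isochromen-1-one]
Conditions: LiN(iPr)2 (3.3 equiv), THF, −78 °C; then 2, −78 °C → rt; aq HCl work-up
Reagents that add atoms: none
Why: Lateral lithiation of the o-toluate (phenol masked in situ as its lithium phenoxide) gives a benzylic anion that should add 1,2 to the non-enolisable ketone 2, and the tertiary alkoxide closes onto the neighbouring ester (toluate anion addition–lactonisation), which creates the temporary lactone ring and no stereocentre because the two aryl groups are identical.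

Step 2
Reactants: 3 lactone phenol
Product: 4 lactone triflate [3,3-bis(3,4-dimethoxyphenyl)-6-methoxy-1-oxo-3,4-dihydro-1H-isochromen-8-yl trifluoromethanesulfonate]
Conditions: Tf2O, pyridine, CH2Cl2, 0 °C
Reagents that add atoms: trifluoromethanesulfonic anhydride, O=S(=O)(OS(=O)(=O)C(F)(F)F)C(F)(F)F
Why: Standard O-sulfonylation of the chelated phenol installs the cross-coupling handle and, as an electron-withdrawing group on ring C, should suppress protodecarboxylation in the acid step that follows.

Step 3
Reactants: 4 lactone triflate
Product: 6 enone triflate [10-(3,4-dimethoxyphenyl)-2,7,8-trimethoxy-5-oxo-5H-dibenzo[a,d][7]annulen-4-yl trifluoromethanesulfonate], via alkene acid 5 (not isolated)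
Conditions: TfOH (0.3 equiv), (CF3CO)2O (3 equiv), CH2Cl2 (high dilution), 0 °C → rt
Reagents that add atoms: none
Why: Acid ionises the doubly benzylic lactone C–O bond and E1 proton loss gives alkene acid 5, whose mixed trifluoroacetic anhydride undergoes intramolecular Friedel–Crafts acylation para to a methoxy group of the veratryl ring lying cis to ring C, a ring that is always available because both alkene substituents are the same, so the seven-membered ring should close without any E/Z issue.

Step 4
Reactants: 6 enone triflate; 7 (2,4-dimethoxyphenyl)boronic acid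
Product: 8 biaryl enone [4-(2,4-dimethoxyphenyl)-10-(3,4-dimethoxyphenyl)-2,7,8-trimethoxy-5H-dibenzo[a,d][7]annulen-5-one]
Conditions: Pd(OAc)2 (5 mol %), SPhos, K3PO4, toluene/H2O, 90 °C
Reagents that add atoms: none
Why: Suzuki–Miyaura coupling of a ketone-activated aryl triflate with an electron-rich boronic acid is well precedented for ortho-substituted partners with a bulky biarylphosphine, and ring A is brought in only now so that its very nucleophilic positions never meet the acylating medium.

Step 5
Reactants: 8 biaryl enone
Product: 9 saturated ketone [(10S)-4-(2,4-dimethoxyphenyl)-10-(3,4-dimethoxyphenyl)-2,7,8-trimethoxy-10,11-dihydro-5H-dibenzo[a,d][7]annulen-5-one]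
Conditions: H2 (50 bar), [Ir(cod)(L)]BArF (2 mol %, L = tBu-PHOX, used as whichever enantiomer delivers (10S)-9), CH2Cl2, rt
Reagents that add atoms: none
Why: Iridium-catalysed asymmetric hydrogenation of an unfunctionalised trisubstituted aryl alkene whose geometry is fixed by the ring should add hydrogen to one enantiotopic face under control of the chiral P,N ligand and set the (10S) stereocentre, leaving the diaryl ketone untouched.

Step 6
Reactants: 9 saturated ketone
Product: 11 methylidene compound [(10S)-4-(2,4-dimethoxyphenyl)-10-(3,4-dimethoxyphenyl)-2,7,8-trimethoxy-5-methylidene-10,11-dihydro-5H-dibenzo[a,d][7]annulene], via tertiary carbinol 10 (not isolated)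
Conditions: MeMgBr, THF, 0 → 40 °C; then H2O; crude carbinol, p-TsOH·H2O (cat.), toluene, 60 °C
Reagents that add atoms: methylmagnesium bromide, C[Mg]Br
Why: Grignard 1,2-addition to the non-enolisable diaryl ketone followed by acid-catalysed E1 dehydration, in which only the new methyl group can lose a proton, should give the exocyclic 1,1-diarylethylene without touching C10.

Step 7
Reactants: 11 methylidene compound
Product: 13 heptamethyl ether of the target [(R) at the methine bonded to rings B and C; (S) at the methine bearing ring D], via dearomatised polyene 12 (not isolated)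
Conditions: hν (300 nm, Pyrex), degassed cyclohexane/benzene (2 mM), Ar, rt
Reagents that add atoms: none
Why: Excitation of the 2-vinylbiaryl chromophore triggers a conrotatory 6π electrocyclisation in which the methylidene carbon bonds to the unsubstituted ortho carbon of ring A to give polyene 12, and a thermal suprafacial [1,5]-hydrogen shift then carries the hydrogen of that ring A carbon to the former alkene carbon C5, rearomatising rings A and C. The closest known reaction is the non-oxidative photocyclisation of 2-vinylbiphenyls and 2-(1-arylvinyl)biphenyls to 9,10-dihydrophenanthrenes. The six-membered ring closes in electrocyclic mode, its six atoms being the hexatriene itself (formally 6-endo at the alkene), so it does not matter that the ring A carbon is meta to both methoxy groups. The new methine stereocentre is controlled by C10: a pseudo-axial ring D (avoiding peri strain with H9) fixes one boat of the seven-membered ring, the boat fixes the helicity of the hexatriene, ring A reaches only the convex face of the alkene, and the hydrogen migrates on that same face, anti to ring D, which should give the (R) methine with the two methine hydrogens cis. Selectivity between the two ortho carbons of ring A is secured because closure onto the methoxy-bearing carbon gives a polyene with no migrating hydrogen that can only revert, and ring B offers no second hexatriene because it has no ortho aryl group. Rigorous exclusion of oxygen keeps 12 from being oxidised to the phenanthrene.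

Step 8
Reactants: 13 heptamethyl ether
Product: 14 target CNP0306974.1
Conditions: BBr3 (excess), CH2Cl2, −78 °C → rt; then H2O
Reagents that add atoms: none
Why: Exhaustive Lewis-acid ether cleavage with BBr3 removes all seven methyl groups by bromide attack at the methyl carbons, so neither benzylic stereocentre is involved.

**Compound list**
1 | methyl 2-hydroxy-4-methoxy-6-methylbenzoate | COC(=O)c1c(C)cc(OC)cc1O | starting material
2 | bis(3,4-dimethoxyphenyl)methanone | COc1ccc(cc1OC)C(=O)c1ccc(OC)c(OC)c1 | starting material
3 | lactone phenol, 3,3-bis(3,4-dimethoxyphenyl)-8-hydroxy-6-methoxy-3,4-dihydro-1H-isochromen-1-one | COc1cc(O)c2C(=O)OC(c3ccc(OC)c(OC)c3)(c3ccc(OC)c(OC)c3)Cc2c1 | intermediate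
4 | lactone triflate, 8-O-triflate of 3 | COc1cc(OS(=O)(=O)C(F)(F)F)c2C(=O)OC(c3ccc(OC)c(OC)c3)(c3ccc(OC)c(OC)c3)Cc2c1 | intermediate
5 | alkene acid, 2-[2,2-bis(3,4-dimethoxyphenyl)ethenyl]-4-methoxy-6-(trifluoromethylsulfonyloxy)benzoic acid | COc1cc(OS(=O)(=O)C(F)(F)F)c(C(=O)O)c(C=C(c2ccc(OC)c(OC)c2)c2ccc(OC)c(OC)c2)c1 | intermediate
6 | enone triflate, 10-(3,4-dimethoxyphenyl)-2,7,8-trimethoxy-5-oxo-5H-dibenzo[a,d][7]annulen-4-yl trifluoromethanesulfonate | COc1cc(OS(=O)(=O)C(F)(F)F)c2C(=O)c3cc(OC)c(OC)cc3C(c3ccc(OC)c(OC)c3)=Cc2c1 | intermediate
7 | (2,4-dimethoxyphenyl)boronic acid | COc1ccc(B(O)O)c(OC)c1 | starting material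
8 | biaryl enone, 4-(2,4-dimethoxyphenyl)-10-(3,4-dimethoxyphenyl)-2,7,8-trimethoxy-5H-dibenzo[a,d][7]annulen-5-one | COc1ccc(c(OC)c1)-c1cc(OC)cc2c1C(=O)c1cc(OC)c(OC)cc1C(c1ccc(OC)c(OC)c1)=C2 | intermediate
9 | saturated ketone, (10S)-10,11-dihydro derivative of 8 | COc1ccc(c(OC)c1)-c1cc(OC)cc2c1C(=O)c1cc(OC)c(OC)cc1[C@H](c1ccc(OC)c(OC)c1)C2 | intermediate
10 | tertiary carbinol, (10S)-5-methyl-5-ol from 9 (both C5 epimers) | COc1ccc(c(OC)c1)-c1cc(OC)cc2c1C(C)(O)c1cc(OC)c(OC)cc1[C@H](c1ccc(OC)c(OC)c1)C2 | intermediate
11 | methylidene compound, (10S)-5-methylidene analogue of 9 | COc1ccc(c(OC)c1)-c1cc(OC)cc2c1C(=C)c1cc(OC)c(OC)cc1[C@H](c1ccc(OC)c(OC)c1)C2 | intermediate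
12 | dearomatised polyene: former ortho CH of ring A now sp3, bonded to the new CH2, its H on the face that becomes the methine H; ring A=ring C and ring C=C5 double bonds | COC1=C[C@@H]2CC(c3cc(OC)c(OC)cc3[C@H](c3ccc(OC)c(OC)c3)C3)=C4C3=CC(OC)=CC4=C2C(OC)=C1 | intermediate
13 | heptamethyl ether of the target, (R) at the ring B/ring C methine, (S) at the ring D methine | COc1cc(OC)c2c(c1)C[C@@H]1c3cc(OC)c(OC)cc3[C@H](c3ccc(OC)c(OC)c3)Cc3cc(OC)cc-2c31 | intermediate
14 | CNP0306974.1 | Oc1cc(O)c2c(c1)C[C@@H]1c3cc(O)c(O)cc3[C@H](c3ccc(O)c(O)c3)Cc3cc(O)cc-2c31 | target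

**Step count and risks**
Total step count: 8. Longest linear sequence: 8 steps (1 → 14).

Step 7. In the dearomatised intermediate the hydrogen shift may be outrun by cycloreversion or by adventitious oxidation, or hydrogen may be delivered with poor facial selectivity.
Fallback, from 11 back to 13: irradiation of 11 with iodine and propylene oxide (oxidative Mallory-type photocyclisation) traps the closed form irreversibly as the (S)-configured heptamethoxy phenanthrene, the 9,10-didehydro analogue of 13, F1. Hydrogenation of its 9,10-bond (H2, Pd on carbon, EtOAc/AcOH) from the convex face, anti to ring D, should then give 13. The methine is thus set by an external reagent instead of a sigmatropic shift.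

Step 5. The crowded triaryl alkene may take up hydrogen slowly, or the catalyst may discriminate its faces poorly.
Fallback, from 8 back to 9: Corey–Bakshi–Shibata reduction of the diaryl ketone (Me-CBS oxazaborolidine, BH3·SMe2), whose two aryl flanks differ strongly in bulk, should give the (5S)-configured alkene carbinol F2. Its pseudo-axial hydroxyl group lies over the alkene and should direct hydrogenation with [Ir(cod)(PCy3)(py)]PF6 to the same face, giving the (5S,10S)-configured saturated carbinol F3. Dess–Martin oxidation erases the temporary carbinol stereocentre and returns 9.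

Step 3. The electron-rich triarylethylene or its cation may oligomerise, or the benzoic acid may lose CO2, before acylation occurs.
Fallback, from 4 back to 6: ionic hydrogenation of the lactone (Et3SiH, CF3CO2H) gives the saturated acid 2-[2,2-bis(3,4-dimethoxyphenyl)ethyl]-4-methoxy-6-(trifluoromethylsulfonyloxy)benzoic acid F4. Classical Friedel–Crafts acylation of this alkene-free acid ((CF3CO)2O, TfOH) gives the racemic saturated ketone triflate F5. Dehydrogenation with DDQ (hydride abstraction at the diarylmethine, then proton loss) restores the ring alkene of 6.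

**Further compounds**
F1 | step 7 | (S)-configured heptamethoxy phenanthrene, 9,10-didehydro analogue of 13 | COc1cc(OC)c2c(c1)cc1-c3cc(OC)c(OC)cc3[C@H](c3ccc(OC)c(OC)c3)Cc3cc(OC)cc2c31
F2 | step 5 | (5S)-4-(2,4-dimethoxyphenyl)-10-(3,4-dimethoxyphenyl)-2,7,8-trimethoxy-5H-dibenzo[a,d][7]annulen-5-ol | COc1ccc(c(OC)c1)-c1cc(OC)cc2c1[C@@H](O)c1cc(OC)c(OC)cc1C(c1ccc(OC)c(OC)c1)=C2
F3 | step 5 | (5S,10S)-4-(2,4-dimethoxyphenyl)-10-(3,4-dimethoxyphenyl)-2,7,8-trimethoxy-10,11-dihydro-5H-dibenzo[a,d][7]annulen-5-ol | COc1ccc(c(OC)c1)-c1cc(OC)cc2c1[C@@H](O)c1cc(OC)c(OC)cc1[C@H](c1ccc(OC)c(OC)c1)C2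
F4 | step 3 | 2-[2,2-bis(3,4-dimethoxyphenyl)ethyl]-4-methoxy-6-(trifluoromethylsulfonyloxy)benzoic acid | COc1cc(OS(=O)(=O)C(F)(F)F)c(C(=O)O)c(CC(c2ccc(OC)c(OC)c2)c2ccc(OC)c(OC)c2)c1
F5 | step 3 | racemic 10-(3,4-dimethoxyphenyl)-2,7,8-trimethoxy-5-oxo-10,11-dihydro-5H-dibenzo[a,d][7]annulen-4-yl trifluoromethanesulfonate | COc1cc(OS(=O)(=O)C(F)(F)F)c2C(=O)c3cc(OC)c(OC)cc3C(c3ccc(OC)c(OC)c3)Cc2c1
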